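**Retrosynthetic overview**
1. Feature: on the exocyclic C2=Cα bond of the cyclohexane (C1–C6), the formyl carbon Cf lies cis to C1, and the arm on C1 begins with Cc. A Cf–Cc bond therefore converts enal plus arm into a cyclopentenone (Cf, Cα, C2, C1, Cc) fused on C1–C2, and in that ring the required geometry is the only one possible.
2. Endgame cuts: C11 acetate and Ca myristate; Cf enal from its ester; Cb–Ca by Wittig reaction on the Cc aldehyde; Cf–Cc by α-ketol cleavage of the bicyclic enone; C8–C9 by Negishi coupling with an (E)-vinyl iodide (C9–C18).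
3. Key cut: enone to 1,7-enyne plus CO (Pauson–Khand). The cyclohexane and the cyclopentenone form together in this step and are the only carbocycles made. The five-membered ring is opened again later.
4. For the key step O5 and O8 are tied into a di-tert-butylsilylene ring, so that only one chair is open to the closing ring. That chair fixes C1.
5. The enyne comes from (S)-linalool, which supplies C5. C6 is set by a reagent-controlled cyclopropanation followed by cyclopropylmethyl-lithium opening, because the CH3 and CH2R groups on C5 are too alike to steer an acyclic rearrangement.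

Key step: step 15

Atom labels: ring C1 (CH with the arm Cc–Cb–Ca–O), C2 (alkylidene carbon), C3, C4, C5 (methyl carbinol, O5), C6 (quaternary). Cα is the exocyclic carbon and Cf the formyl carbon. The side chain runs C7–C18, O8 is the temporary oxygen on C8, and C11 bears the acetate. The target is 1R,5S,6S,11R, with C2=Cα Z, C9=C10 E and C13=C14 E.
Remark: (S)-(+)-linalool is taken as the enantiopure commercial terpene. Its optical purity passes unchanged into C5.

**Step 1**
Reactants: 1 (S)-(+)-linalool
Product: 2 (2S)-6-methyl-2-(oxiran-2-yl)hept-5-en-2-ol (both oxirane epimers)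
Conditions: VO(acac)2 (2 mol %), t-BuOOH (1.2 equiv), toluene, 0 °C → rt
Reagents that add atoms: tert-butyl hydroperoxide, CC(C)(C)OO
Why: Hydroxyl-directed vanadium epoxidation, in which the tertiary allylic alkoxide binds the metal peroxide and passes oxygen to the adjacent vinyl group faster than the remote trisubstituted alkene reacts; C5 is untouched and the uncontrolled oxirane centre is erased in step 3.

**Step 2**
Reactants: 2 epoxy alcohol
Product: 3 (3S)-3,7-dimethyloct-6-ene-2,3-diol (both C2 epimers)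
Conditions: LiAlH4, THF, 0 °C → rt
Reagents that add atoms: none
Why: SN2 hydride opening of a monosubstituted epoxide at its unhindered CH2 terminus gives the methyl carbinol.

**Step 3**
Reactants: 3 diol
Product: 4 (3S)-3-hydroxy-3,7-dimethyloct-6-en-2-one
Conditions: IBX, EtOAc, 75 °C
Reagents that add atoms: none
Why: IBX oxidation converts the secondary alcohol of a 1,2-diol into the α-ketol without C–C cleavage, while the tertiary C5 carbinol and the alkene are inert.

**Step 4**
Reactants: 4 α-ketol
Product: 5 (3S)-3-(tert-butyldimethylsilyloxy)-3,7-dimethyloct-6-en-2-one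
Conditions: TBSOTf, 2,6-lutidine, CH2Cl2, 0 °C → rt
Reagents that add atoms: tert-butyldimethylsilyl triflate, CC(C)(C)[Si](C)(C)OS(=O)(=O)C(F)(F)F
Why: Silyl triflate silylation is strong enough for a tertiary carbinol, and TBS is chosen because it must resist O-to-C migration to an alkyllithium three atoms away in step 9.

**Step 5**
Reactants: 5 silyloxy ketone; 6 triethyl phosphonoacetate
Product: 7 ethyl (2E,4S)-4-(tert-butyldimethylsilyloxy)-3,4,8-trimethylnona-2,7-dienoate
Conditions: NaH, THF, 0 °C → reflux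
Reagents that add atoms: none
Why: Horner–Wadsworth–Emmons olefination of a methyl ketone, in which the fully substituted C5 group takes the position trans to the ester and should give mainly the E alkene (any Z isomer is removed by chromatography).

**Step 6**
Reactants: 7 enoate
Product: 8 (2E,4S)-4-(tert-butyldimethylsilyloxy)-3,4,8-trimethylnona-2,7-dien-1-ol
Conditions: DIBAL-H (2.5 equiv), CH2Cl2, −78 °C
Reagents that add atoms: none
Why: 1,2-Reduction of the conjugated ester by DIBAL-H leaves the alkene geometry and the silyl ether intact.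

**Step 7**
Reactants: 8 allylic alcohol
Product: 9 {(1S,2S)-2-[(2S)-2-(tert-butyldimethylsilyloxy)-6-methylhept-5-en-2-yl]-2-methylcyclopropyl}methanol
Conditions: Et2Zn, CH2I2, DME, (4R,5R)-2-butyl-N,N,N′,N′-tetramethyl-1,3,2-dioxaborolane-4,5-dicarboxamide (1.2 equiv), CH2Cl2, −10 °C → rt
Reagents that add atoms: diiodomethane, ICI
Why: Charette asymmetric Simmons–Smith cyclopropanation adds methylene (the future C7) suprafacially to the E alkene from the face chosen by the alkoxide-bound (4R,5R)-dioxaborolane (the sense established for E-3-substituted allylic alcohols), so C6 is set by alkene geometry plus reagent rather than by C5, and the undirected prenyl alkene reacts much more slowly.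

**Step 8**
Reactants: 9 cyclopropylmethanol
Product: 10 tert-butyl({(2S)-2-[(1S,2S)-2-(iodomethyl)-1-methylcyclopropyl]-6-methylhept-5-en-2-yl}oxy)dimethylsilane
Conditions: I2, PPh3, imidazole, CH2Cl2, 0 °C
Reagents that add atoms: iodine, II
Why: Appel-type iodination runs by SN2 at the primary carbon, so no cyclopropylcarbinyl cation forms and the three-membered ring stays closed.

**Step 9**
Reactants: 10 cyclopropylmethyl iodide
Product: 13 (3S,4S)-4-(tert-butyldimethylsilyloxy)-3,4,8-trimethyl-3-vinylnon-7-en-1-ol, via cyclopropylmethyllithium 11 (not isolated), via homoallyllithium 12 (not isolated)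
Conditions: t-BuLi (2.1 equiv), pentane/Et2O, −78 → 0 °C; CH2O (gas), −78 °C → rt
Reagents that add atoms: formaldehyde, C=O
Why: Lithium–iodine exchange is followed by the cyclopropylmethyl-to-homoallyl lithium rearrangement, which breaks C1–C7 because that gives a primary rather than a tertiary carbanion; C6 keeps its four ligands in place, C1=Cc becomes the vinyl group, and C7–Li adds to formaldehyde to bring in C8.

**Step 10**
Reactants: 13 silyl ether alcohol
Product: 14 (3S,4S)-3,4,8-trimethyl-3-vinylnon-7-ene-1,4-diol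
Conditions: TBAF, THF, 50 °C
Reagents that add atoms: none
Why: Fluoride-driven Si–O cleavage frees O5, and nothing else in the molecule is fluoride- or base-sensitive.

**Step 11**
Reactants: 14 1,4-diol
Product: 15 (4S,5S)-2,2-di-tert-butyl-4,5-dimethyl-4-(4-methylpent-3-en-1-yl)-5-vinyl-1,3,2-dioxasilepane
Conditions: t-Bu2Si(OTf)2, 2,6-lutidine, CH2Cl2, 0 → 40 °C
Reagents that add atoms: di-tert-butylsilyl bis(triflate), CC(C)(C)[Si](OS(=O)(=O)C(F)(F)F)(OS(=O)(=O)C(F)(F)F)C(C)(C)C
Why: Cyclic silylene protection of a diol, in which primary O8 is silylated first and the second Si–O bond then closes intramolecularly on O5, giving the seven-membered tether needed in step 15.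

**Step 12**
Reactants: 15 silepane diene
Product: 17 3-[(4S,5S)-2,2-di-tert-butyl-4,5-dimethyl-5-vinyl-1,3,2-dioxasilepan-4-yl]propanal, via secondary ozonide 16 (not isolated)
Conditions: O3 (to the fading of Sudan Red 7B), CH2Cl2, −78 °C; Me2S
Reagents that add atoms: ozone, [O-][O+]=O
Why: Chemoselective ozonolysis consumes the electron-rich trisubstituted alkene before the monosubstituted vinyl group on the quaternary carbon, with the dye marking the end point.

**Step 13**
Reactants: 17 aldehyde
Product: 18 (4S,5S)-4-(but-3-yn-1-yl)-2,2-di-tert-butyl-4,5-dimethyl-5-vinyl-1,3,2-dioxasilepane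
Conditions: dimethyl (1-diazo-2-oxopropyl)phosphonate, K2CO3, MeOH, 0 °C → rt
Reagents that add atoms: dimethyl (1-diazo-2-oxopropyl)phosphonate, COP(=O)(OC)C(=[N+]=[N-])C(C)=O
Why: The Ohira–Bestmann form of the Seyferth–Gilbert homologation turns the C2 aldehyde into the terminal alkyne (adding Cα) under carbonate conditions that the hindered silylene tolerates.

**Step 14**
Reactants: 18 terminal alkyne
Product: 20 (4S,5S)-2,2-di-tert-butyl-4,5-dimethyl-4-(pent-3-yn-1-yl)-5-vinyl-1,3,2-dioxasilepane (the 1,7-enyne), via lithium acetylide 19 (not isolated)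
Conditions: n-BuLi, THF, −78 °C; MeI, −78 °C → rt
Reagents that add atoms: iodomethane, CI
Why: Acetylide formation and SN2 methylation place the Cα methyl group, and the only acidic C–H is the alkyne hydrogen.

**Step 15**
Reactants: 20 1,7-enyne
Product: 22 (6S,7S,7aR)-3,6,7-trimethyl-1,4,5,6,7,7a-hexahydro-2H-inden-2-one whose C6–O and C7–CH2CH2–O are joined through Si(t-Bu)2 (trans-fused dioxasilepane; 1R,5S,6S in target labels), via hexacarbonyldicobalt complex 21 (not isolated)
Conditions: Co2(CO)8 (1.1 equiv), CH2Cl2, rt; NMO (8 equiv), 0 °C → rt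
Reagents that add atoms: dicobalt octacarbonyl (source of Cf=O), O=C=[Co](=C=O)(=C=O)(=C=O)[Co](=C=O)(=C=O)(=C=O)=C=O
Why: This is an intramolecular Pauson–Khand reaction of a 1,7-enyne to a bicyclo[4.3.0]nonenone, a known reaction type: the alkyne replaces two CO ligands to give cluster 21, N-oxide removal of a further CO frees a site for the vinyl group, the vinyl CH (C1) inserts into the Co–C2 bond, CO migrates into the Co–Cc bond, and reductive elimination joins the acyl carbon Cf to Cα. The cyclohexane (C1–C6) closes in the exo sense, with C1 bonding to the inner alkyne carbon while Cc stays outside the ring on cobalt, and the cyclopentenone (Cf, Cα, C2, C1, Cc) closes inside the cobaltacycle by the CO insertion/reductive elimination pair. C1 is the only new stereocentre: Cc must lie in the plane of the C2=Cα unit and is therefore equatorial on the forming chair, and because the dioxasilepane cannot span an antiperiplanar O5–C5–C6–C7 array, only the chair with O5 and C7 equatorial and both methyl groups axial is open, which places the equatorial Cc cis to the C6 methyl group (1R). The step therefore needs π-facial selectivity at the vinyl group, which two separate ethers on O5 and O8 would not secure because their two chairs differ little in energy; the regiochemistry is fixed by the tether length and no other alkene is present. Closure is favoured by the buttressing of C5 against C6 and by the silepane, which keep the two unsaturated arms gauche, and a terminal vinyl group with a methyl-capped alkyne is among the better partner pairs for this reaction. The new ring holds Cf and C1 on the same side of C2=Cα, which is the enal geometry of the target and cannot be lost before the Cf–Cc bond is cut.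

**Step 16**
Reactants: 22 tricyclic enone
Product: 23 (6S,7S,7aR)-6-[di-tert-butyl(fluoro)silyloxy]-7-(2-hydroxyethyl)-3,6,7-trimethyl-1,4,5,6,7,7a-hexahydro-2H-inden-2-one
Conditions: BF3·SMe2, CH2Cl2, 0 °C; aq. NaHCO3
Reagents that add atoms: boron trifluoride–dimethyl sulfide, C[S+](C)[B-](F)(F)F
Why: Regioselective mono-opening of a cyclic di-tert-butylsilylene ether, in which boron binds the less hindered primary O8 and passes fluoride to silicon, frees C8–OH, leaves O5 as the robust fluorosilyl ether, and releases the tether so the ring can flip once Cc becomes a free substituent.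

**Step 17**
Reactants: 23 enone alcohol
Product: 24 (6S,7S,7aR)-6-[di-tert-butyl(fluoro)silyloxy]-7-(2-iodoethyl)-3,6,7-trimethyl-1,4,5,6,7,7a-hexahydro-2H-inden-2-one
Conditions: I2, PPh3, imidazole, CH2Cl2, 0 °C
Reagents that add atoms: iodine, II
Why: Appel-type iodination of the primary alcohol, with O5 masked so that no tetrahydrofuran can form by O5 attack on C8.

**Step 18**
Reactants: 25 geranyl chloride
Product: 27 (3E)-4,8-dimethylnona-3,7-dienoic acid, via geranylbarium chloride 26 (not isolated)
Conditions: BaI2, lithium biphenylide, THF, rt; 25, −78 °C; CO2, −78 °C; 1 M HCl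
Reagents that add atoms: carbon dioxide, O=C=O
Why: α-Selective carboxylation of an allylbarium reagent, which unlike the magnesium analogue reacts at the unsubstituted allyl terminus (C12) and keeps the E geometry at −78 °C, so C11 is attached to C12.

**Step 19**
Reactants: 27 acid
Product: 28 (3E)-N-methoxy-N,4,8-trimethylnona-3,7-dienamide
Conditions: MeONHMe·HCl, EDC·HCl, Et3N, DMAP (cat.), CH2Cl2, 0 °C → rt
Reagents that add atoms: N,O-dimethylhydroxylamine hydrochloride, CNOC.Cl
Why: Carbodiimide amidation to the Weinreb amide is mild enough to keep the β,γ-alkene out of conjugation.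

**Step 20**
Reactants: 28 Weinreb amide; 29 trimethylsilylacetylene
Product: 30 (5E)-6,10-dimethyl-1-(trimethylsilyl)undeca-5,9-dien-1-yn-3-one
Conditions: 29, n-BuLi, THF, −78 °C; 28, −78 → −20 °C; cold aq. NH4Cl
Reagents that add atoms: none
Why: Weinreb ketone synthesis, in which the chelated adduct stops at single addition and collapses to the ynone only on the cold, nearly neutral quench.

**Step 21**
Reactants: 30 ynone
Product: 31 (3R,5E)-6,10-dimethyl-1-(trimethylsilyl)undeca-5,9-dien-1-yn-3-ol
Conditions: Ru[(R,R)-TsDPEN](p-cymene) (1 mol %), i-PrOH, rt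
Reagents that add atoms: none
Why: Noyori asymmetric transfer hydrogenation of an alkynyl ketone, in which the alkynyl group plays the part of the aryl group so that the (R,R) catalyst should deliver hydride to give (R)-C11, and the base-free medium spares the doubly activated C12 methylene.

**Step 22**
Reactants: 31 silylalkynol
Product: 32 (3R,5E)-6,10-dimethylundeca-5,9-dien-1-yn-3-ol
Conditions: K2CO3 (cat.), MeOH, rt
Reagents that add atoms: none
Why: Methanolysis of the alkynyl C–Si bond frees the terminal alkyne without touching C11.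

**Step 23**
Reactants: 32 propargylic alcohol
Product: 34 (1E,3R,5E)-1-iodo-2,6,10-trimethylundeca-1,5,9-trien-3-ol, via alkenylalane 33 (not isolated)
Conditions: AlMe3 (3 equiv), Cp2ZrCl2 (0.3 equiv), CH2Cl2, 0 °C → rt; I2, THF, −30 °C
Reagents that add atoms: trimethylaluminium, C[Al](C)C; iodine, II
Why: Zirconium-catalysed carboalumination adds CH3 (to C10) and Al (to C9) syn across the terminal alkyne, and iodinolysis with retention fixes the E C9=C10 geometry, while the trisubstituted alkenes do not carbometalate.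

**Step 24**
Reactants: 34 iodo alcohol
Product: 35 tert-butyl{[(1E,3R,5E)-1-iodo-2,6,10-trimethylundeca-1,5,9-trien-3-yl]oxy}dimethylsilane
Conditions: TBSCl, imidazole, DMF, rt
Reagents that add atoms: tert-butyldimethylsilyl chloride, CC(C)(C)[Si](C)(C)Cl
Why: Standard silylation masks O11 against the organozinc, the amide base and DIBAL-H of later steps.

**Step 25**
Reactants: 24 alkyl iodide; 35 vinyl iodide
Product: 37 (6S,7S,7aR)-7-[(3E,5R,7E)-5-(tert-butyldimethylsilyloxy)-4,8,12-trimethyltrideca-3,7,11-trien-1-yl]-6-[di-tert-butyl(fluoro)silyloxy]-3,6,7-trimethyl-1,4,5,6,7,7a-hexahydro-2H-inden-2-one, via alkylzinc iodide 36 (not isolated)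
Conditions: Zn dust (BrCH2CH2Br, TMSCl), DMA, 40 °C; 35, PdCl2(dppf) (5 mol %), THF, rt → 45 °C
Reagents that add atoms: none
Why: Negishi sp3–sp2 coupling, in which zinc inserts into the primary C8–I bond without touching the fully β-substituted enone, the vinyl iodide couples with retention of its E geometry, and the wide-bite-angle dppf ligand holds back β-hydride elimination.

**Step 26**
Reactants: 37 enone
Product: 39 1-hydroxy derivative of 37 (OH on Cc, either epimer), via lithium enolate 38 (not isolated)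
Conditions: LiHMDS, THF, −78 °C; 2-(phenylsulfonyl)-3-phenyloxaziridine, −78 °C
Reagents that add atoms: 2-(phenylsulfonyl)-3-phenyloxaziridine, O=S(=O)(c1ccccc1)N1OC1c1ccccc1
Why: Kinetic deprotonation of the cyclopentenone at the α′ carbon Cc followed by Davis oxidation gives the α′-ketol, and its new carbinol centre is of no consequence because Cc becomes sp2 in step 27.

**Step 27**
Reactants: 39 α′-hydroxy enone
Product: 40 methyl (2Z)-2-{(2R,3S,4S)-3-[(3E,5R,7E)-5-(tert-butyldimethylsilyloxy)-4,8,12-trimethyltrideca-3,7,11-trien-1-yl]-4-[di-tert-butyl(fluoro)silyloxy]-2-formyl-3,4-dimethylcyclohexylidene}propanoate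
Conditions: Pb(OAc)4, MeOH/toluene 1:1, 0 °C
Reagents that add atoms: methanol, CO
Why: Lead tetraacetate (Criegee-type) cleavage of the α-ketol through its methanol hemiketal cuts Cf–Cc into the Cf methyl ester and the Cc aldehyde, and since C2=Cα takes no part, the ester stays cis to C1.

**Step 28**
Reactants: 40 ester aldehyde; 41 methyl (triphenylphosphoranylidene)acetate
Product: 42 the analogue of 40 with C1–CH=CH–CO2Me (E) in place of C1–CHO
Conditions: toluene, 50 °C
Reagents that add atoms: none
Why: Wittig olefination with a stabilised ylide adds Cb and Ca E-selectively under nearly neutral conditions, and C1 is not endangered because allylic strain against the Cf ester pushes the C1 arm axial in the untethered ring, which makes the natural epimer the more stable one.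

**Step 29**
Reactants: 42 bis-enoate
Product: 43 the analogue of 42 with C1–CH2CH2–CO2Me
Conditions: Cu(OAc)2·H2O (5 mol %), 1,2-bis(diphenylphosphino)benzene (5 mol %), PhSiH3, t-BuOH, toluene, rt
Reagents that add atoms: none
Why: Copper hydride conjugate reduction attacks only the disubstituted enoate, since the tetrasubstituted C2=Cα enoate is too hindered at its β carbon and the three isolated alkenes are not acceptors.

**Step 30**
Reactants: 43 diester
Product: 44 (2Z)-2-{(2R,3S,4S)-…-2-(3-hydroxypropyl)-3,4-dimethylcyclohexylidene}propan-1-ol (other substituents as in 40)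
Conditions: DIBAL-H (5 equiv), CH2Cl2, −78 °C
Reagents that add atoms: none
Why: DIBAL-H reduces both esters to primary alcohols (Ca–OH and the allylic Cf–OH) at a temperature at which the shielded Si–F and Si–O bonds should hold.

**Step 31**
Reactants: 44 diol
Product: 45 the corresponding (2Z)-propanal (Cf = CHO, Ca–OH free)
Conditions: MnO2, CH2Cl2, rt
Reagents that add atoms: none
Why: Manganese dioxide oxidises only the allylic alcohol, giving the tetrasubstituted enal with its geometry unchanged and leaving the saturated Ca–OH.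

**Step 32**
Reactants: 45 hydroxy enal; 46 tetradecanoyl (myristoyl) chloride
Product: 47 Ca tetradecanoate of 45
Conditions: pyridine, DMAP (cat.), CH2Cl2, 0 °C
Reagents that add atoms: none
Why: Acylation of the only free hydroxyl group installs the myristate.

**Step 33**
Reactants: 47 bis-silyl ether
Product: 48 the 5,11-diol (target lacking the acetyl group)
Conditions: HF·pyridine, pyridine, THF, 0 °C → rt
Reagents that add atoms: none
Why: Buffered fluoride cleaves both the secondary TBS ether and the fluorosilyl ether, while the enal, the ester and the trisubstituted alkenes tolerate the medium.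

**Step 34**
Reactants: 48 diol
Product: 49 CNP0184857.1 (target)
Conditions: Ac2O (1.2 equiv), pyridine, DMAP (cat.), CH2Cl2, 0 °C
Reagents that add atoms: acetic anhydride, CC(=O)OC(C)=O
Why: Selective acetylation, in which the secondary allylic C11–OH is acylated while the tertiary C5–OH next to the quaternary C6 is too hindered to react.

**Compound list**
1 | (S)-(+)-linalool | CC(C)=CCC[C@](C)(O)C=C | starting material
2 | (2S)-6-methyl-2-(oxiran-2-yl)hept-5-en-2-ol | CC(C)=CCC[C@](C)(O)C1CO1 | intermediate
3 | (3S)-3,7-dimethyloct-6-ene-2,3-diol | CC(C)=CCC[C@](C)(O)C(C)O | intermediate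
4 | (3S)-3-hydroxy-3,7-dimethyloct-6-en-2-one | CC(C)=CCC[C@](C)(O)C(C)=O | intermediate
5 | (3S)-3-(tert-butyldimethylsilyloxy)-3,7-dimethyloct-6-en-2-one | CC(C)=CCC[C@](C)(O[Si](C)(C)C(C)(C)C)C(C)=O | intermediate
6 | triethyl phosphonoacetate | CCOC(=O)CP(=O)(OCC)OCC | starting material
7 | ethyl (2E,4S)-4-(tert-butyldimethylsilyloxy)-3,4,8-trimethylnona-2,7-dienoate | CC(C)=CCC[C@](C)(O[Si](C)(C)C(C)(C)C)/C(C)=C/C(=O)OCC | intermediate
8 | (2E,4S)-4-(tert-butyldimethylsilyloxy)-3,4,8-trimethylnona-2,7-dien-1-ol | CC(C)=CCC[C@](C)(O[Si](C)(C)C(C)(C)C)/C(C)=C/CO | intermediate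
9 | {(1S,2S)-2-[(2S)-2-(tert-butyldimethylsilyloxy)-6-methylhept-5-en-2-yl]-2-methylcyclopropyl}methanol | CC(C)=CCC[C@](C)(O[Si](C)(C)C(C)(C)C)[C@@]1(C)C[C@@H]1CO | intermediate
10 | cyclopropylmethyl iodide from 9 | CC(C)=CCC[C@](C)(O[Si](C)(C)C(C)(C)C)[C@@]1(C)C[C@@H]1CI | intermediate
11 | cyclopropylmethyllithium | CC(C)=CCC[C@](C)(O[Si](C)(C)C(C)(C)C)[C@@]1(C)C[C@@H]1C[Li] | intermediate
12 | homoallyllithium | CC(C)=CCC[C@](C)(O[Si](C)(C)C(C)(C)C)[C@@](C=C)(C)C[Li] | intermediate
13 | (3S,4S)-4-(tert-butyldimethylsilyloxy)-3,4,8-trimethyl-3-vinylnon-7-en-1-ol | CC(C)=CCC[C@](C)(O[Si](C)(C)C(C)(C)C)[C@@](C=C)(C)CCO | intermediate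
14 | (3S,4S)-3,4,8-trimethyl-3-vinylnon-7-ene-1,4-diol | CC(C)=CCC[C@](C)(O)[C@@](C=C)(C)CCO | intermediate
15 | (4S,5S)-2,2-di-tert-butyl-4,5-dimethyl-4-(4-methylpent-3-en-1-yl)-5-vinyl-1,3,2-dioxasilepane | CC(C)=CCC[C@]1(C)O[Si](C(C)(C)C)(C(C)(C)C)OCC[C@@]1(C)C=C | intermediate
16 | secondary ozonide of 15 | CC1(C)OOC(CC[C@]2(C)O[Si](C(C)(C)C)(C(C)(C)C)OCC[C@@]2(C)C=C)O1 | intermediate
17 | 3-[(4S,5S)-2,2-di-tert-butyl-4,5-dimethyl-5-vinyl-1,3,2-dioxasilepan-4-yl]propanal | O=CCC[C@]1(C)O[Si](C(C)(C)C)(C(C)(C)C)OCC[C@@]1(C)C=C | intermediate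
18 | (4S,5S)-4-(but-3-yn-1-yl)-2,2-di-tert-butyl-4,5-dimethyl-5-vinyl-1,3,2-dioxasilepane | C#CCC[C@]1(C)O[Si](C(C)(C)C)(C(C)(C)C)OCC[C@@]1(C)C=C | intermediate
19 | lithium acetylide of 18 | [Li]C#CCC[C@]1(C)O[Si](C(C)(C)C)(C(C)(C)C)OCC[C@@]1(C)C=C | intermediate
20 | (4S,5S)-2,2-di-tert-butyl-4,5-dimethyl-4-(pent-3-yn-1-yl)-5-vinyl-1,3,2-dioxasilepane (1,7-enyne) | CC#CCC[C@]1(C)O[Si](C(C)(C)C)(C(C)(C)C)OCC[C@@]1(C)C=C | intermediate
21 | hexacarbonyldicobalt complex of 20 | CC12[Co]3(=C=O)(=C=O)(=C=O)[Co]1(=C=O)(=C=O)(=C=O)C23CC[C@]1(C)O[Si](C(C)(C)C)(C(C)(C)C)OCC[C@@]1(C)C=C | intermediate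
22 | Pauson–Khand enone, O5/O8 bridged by Si(t-Bu)2 (1R,5S,6S) | O=C1C[C@@H]2C(=C1C)CC[C@]3(C)O[Si](C(C)(C)C)(C(C)(C)C)OCC[C@@]23C | intermediate
23 | (6S,7S,7aR)-6-[di-tert-butyl(fluoro)silyloxy]-7-(2-hydroxyethyl)-3,6,7-trimethyl-1,4,5,6,7,7a-hexahydro-2H-inden-2-one | O=C1C[C@@H]2C(=C1C)CC[C@](C)(O[Si](F)(C(C)(C)C)C(C)(C)C)[C@@]2(C)CCO | intermediate
24 | 7-(2-iodoethyl) analogue of 23 | O=C1C[C@@H]2C(=C1C)CC[C@](C)(O[Si](F)(C(C)(C)C)C(C)(C)C)[C@@]2(C)CCI | intermediate
25 | geranyl chloride | ClC/C=C(\C)CCC=C(C)C | starting material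
26 | geranylbarium chloride | Cl[Ba]C/C=C(\C)CCC=C(C)C | intermediate
27 | (3E)-4,8-dimethylnona-3,7-dienoic acid | OC(=O)C/C=C(\C)CCC=C(C)C | intermediate
28 | (3E)-N-methoxy-N,4,8-trimethylnona-3,7-dienamide | CON(C)C(=O)C/C=C(\C)CCC=C(C)C | intermediate
29 | trimethylsilylacetylene | C#C[Si](C)(C)C | starting material
30 | (5E)-6,10-dimethyl-1-(trimethylsilyl)undeca-5,9-dien-1-yn-3-one | C[Si](C)(C)C#CC(=O)C/C=C(\C)CCC=C(C)C | intermediate
31 | (3R,5E)-6,10-dimethyl-1-(trimethylsilyl)undeca-5,9-dien-1-yn-3-ol | C[Si](C)(C)C#C[C@@H](C/C=C(\C)CCC=C(C)C)O | intermediate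
32 | (3R,5E)-6,10-dimethylundeca-5,9-dien-1-yn-3-ol | C#C[C@@H](C/C=C(\C)CCC=C(C)C)O | intermediate
33 | (E)-alkenylalane, O-aluminated | C[Al](C)/C=C(\C)[C@@H](C/C=C(\C)CCC=C(C)C)O[Al](C)C | intermediate
34 | (1E,3R,5E)-1-iodo-2,6,10-trimethylundeca-1,5,9-trien-3-ol | I/C=C(\C)[C@@H](C/C=C(\C)CCC=C(C)C)O | intermediate
35 | TBS ether of 34 | I/C=C(\C)[C@@H](C/C=C(\C)CCC=C(C)C)O[Si](C)(C)C(C)(C)C | intermediate
36 | alkylzinc iodide from 24 | O=C1C[C@@H]2C(=C1C)CC[C@](C)(O[Si](F)(C(C)(C)C)C(C)(C)C)[C@@]2(C)CC[Zn]I | intermediate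
37 | coupled enone (full side chain) | O=C1C[C@@H]2C(=C1C)CC[C@](C)(O[Si](F)(C(C)(C)C)C(C)(C)C)[C@@]2(C)CC/C=C(\C)[C@@H](C/C=C(\C)CCC=C(C)C)O[Si](C)(C)C(C)(C)C | intermediate
38 | lithium α′-enolate of 37 | [Li]OC1=C[C@@H]2C(=C1C)CC[C@](C)(O[Si](F)(C(C)(C)C)C(C)(C)C)[C@@]2(C)CC/C=C(\C)[C@@H](C/C=C(\C)CCC=C(C)C)O[Si](C)(C)C(C)(C)C | intermediate
39 | α′-hydroxy enone (OH on Cc) | O=C1C(O)[C@@H]2C(=C1C)CC[C@](C)(O[Si](F)(C(C)(C)C)C(C)(C)C)[C@@]2(C)CC/C=C(\C)[C@@H](C/C=C(\C)CCC=C(C)C)O[Si](C)(C)C(C)(C)C | intermediate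
40 | seco ester aldehyde (Cf CO2Me, Cc CHO) | O=C[C@@H]1/C(=C(/C)C(=O)OC)CC[C@](C)(O[Si](F)(C(C)(C)C)C(C)(C)C)[C@@]1(C)CC/C=C(\C)[C@@H](C/C=C(\C)CCC=C(C)C)O[Si](C)(C)C(C)(C)C | intermediate
41 | methyl (triphenylphosphoranylidene)acetate | COC(=O)C=P(c1ccccc1)(c1ccccc1)c1ccccc1 | starting material
42 | bis-enoate (Cc=Cb E) | COC(=O)/C=C/[C@@H]1/C(=C(/C)C(=O)OC)CC[C@](C)(O[Si](F)(C(C)(C)C)C(C)(C)C)[C@@]1(C)CC/C=C(\C)[C@@H](C/C=C(\C)CCC=C(C)C)O[Si](C)(C)C(C)(C)C | intermediate
43 | diester with saturated Cc–Cb | COC(=O)CC[C@@H]1/C(=C(/C)C(=O)OC)CC[C@](C)(O[Si](F)(C(C)(C)C)C(C)(C)C)[C@@]1(C)CC/C=C(\C)[C@@H](C/C=C(\C)CCC=C(C)C)O[Si](C)(C)C(C)(C)C | intermediate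
44 | Ca,Cf-diol | OCCC[C@@H]1/C(=C(/C)CO)CC[C@](C)(O[Si](F)(C(C)(C)C)C(C)(C)C)[C@@]1(C)CC/C=C(\C)[C@@H](C/C=C(\C)CCC=C(C)C)O[Si](C)(C)C(C)(C)C | intermediate
45 | hydroxy enal | OCCC[C@@H]1/C(=C(/C)C=O)CC[C@](C)(O[Si](F)(C(C)(C)C)C(C)(C)C)[C@@]1(C)CC/C=C(\C)[C@@H](C/C=C(\C)CCC=C(C)C)O[Si](C)(C)C(C)(C)C | intermediate
46 | tetradecanoyl chloride | CCCCCCCCCCCCCC(=O)Cl | starting material
47 | myristate enal, O5 and O11 silylated | CCCCCCCCCCCCCC(=O)OCCC[C@@H]1/C(=C(/C)C=O)CC[C@](C)(O[Si](F)(C(C)(C)C)C(C)(C)C)[C@@]1(C)CC/C=C(\C)[C@@H](C/C=C(\C)CCC=C(C)C)O[Si](C)(C)C(C)(C)C | intermediate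
48 | 5,11-diol | CCCCCCCCCCCCCC(=O)OCCC[C@@H]1/C(=C(/C)C=O)CC[C@](C)(O)[C@@]1(C)CC/C=C(\C)[C@@H](C/C=C(\C)CCC=C(C)C)O | intermediate
49 | CNP0184857.1 | CCCCCCCCCCCCCC(=O)OCCC[C@@H]1/C(=C(/C)C=O)CC[C@](C)(O)[C@@]1(C)CC/C=C(\C)[C@@H](C/C=C(\C)CCC=C(C)C)OC(C)=O | target

**Totals**
Total step count: 34.
Longest linear sequence: 27 steps (steps 1–17 and 25–34). Steps 18–24 form the side branch.

**Steps most likely to fail**

Step 15. Alkene insertion may be slow at the vinyl group on the quaternary carbon. The cobalt cluster would then decay or simply lose the alkyne, or material would leak through a boat-like arrangement and erode the facial selectivity.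
Fallback: starting from enyne 20, a zirconocene-mediated oxidative cyclisation (Cp2ZrCl2, 2 n-BuLi, THF, −78 °C → rt) would give the zirconabicycle F1. That ring closure is reversible, so the ring-fusion centre settles under thermodynamic control, which the silepane biases in the same direction. Carbonylation (CO, 1 atm, 0 °C) and acidic work-up lead back to enone 22.

Step 9. Three processes threaten this step: O-to-C silyl migration onto the alkyllithium, protonation before trapping, and radical leakage during the exchange, which would open the cyclopropane toward C6.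
Fallback: starting from allylic alcohol 8, a Johnson–Claisen rearrangement with triethyl orthoacetate (cat. propionic acid, 140 °C) would give the ethyl ester F2 as a mixture of C6 epimers, since C5 exerts little control. TBAF then removes the silyl group and the alkoxide closes onto the ester. The resulting rigid γ-lactones should be separable by chromatography, so the (4S,5S)-lactone F3 is kept and the C6-epimeric lactone F4 is discarded. LiAlH4 reduction of F3 returns to diol 14.

Step 11. The second Si–O bond to the crowded tertiary O5 may fail to close, leaving open-chain or oligomeric silyl ethers.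
Fallback: starting from diol 14, silylation of the primary hydroxyl with t-Bu2SiHCl (imidazole, DMF) would give the hydrosilyl ether F5. A base-catalysed intramolecular dehydrogenative Si–O coupling (cat. KOt-Bu, THF), driven by loss of hydrogen rather than displacement of triflate, then closes the ring to silepane 15.

**Further compounds**
F1 | step 15 | zirconabicycle (Cp2Zr bonded to Cα and Cc) | CC1=C2CC[C@]3(C)O[Si](C(C)(C)C)(C(C)(C)C)OCC[C@@]3(C)[C@@H]2C[Zr]1(C1C=CC=C1)C1C=CC=C1
F2 | step 9 | ethyl (4S)-4-(tert-butyldimethylsilyloxy)-3,4,8-trimethyl-3-vinylnon-7-enoate (C3 epimers) | CCOC(=O)CC(C)(C=C)[C@@](C)(O[Si](C)(C)C(C)(C)C)CCC=C(C)C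
F3 | step 9 | (4S,5S)-4,5-dimethyl-5-(4-methylpent-3-en-1-yl)-4-vinyldihydrofuran-2(3H)-one | O=C1C[C@@](C)(C=C)[C@](C)(CCC=C(C)C)O1
F4 | step 9 | (4R,5S)-4,5-dimethyl-5-(4-methylpent-3-en-1-yl)-4-vinyldihydrofuran-2(3H)-one | O=C1C[C@](C)(C=C)[C@](C)(CCC=C(C)C)O1
F5 | step 11 | (3S,4S)-1-(di-tert-butylsilyloxy)-3,4,8-trimethyl-3-vinylnon-7-en-4-ol | CC(C)=CCC[C@](C)(O)[C@@](C=C)(C)CCO[SiH](C(C)(C)C)C(C)(C)C
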